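**Retrosynthetic overview**

1. Target 15 is opened across ring C at C3–C4 and O1–C2. This gives the ring A salicylaldehyde 12 (bis-silylated 2,4,6-trihydroxybenzaldehyde) and the ring B arylacetylene 10. Both bonds are made in one pot: rhodium hydroacylation, fluoride unmasking, chalcone isomerase ring closure.
2. Enabling feature: the phenol oxygen O1 on C8a sits ortho to the acyl carbon C4 on C4a (the salicyl unit of ring A). It first chelates rhodium for the formyl C–H insertion and then is the nucleophile onto C2. The 5,7-dihydroxy ring A and 4'-hydroxy ring B make the open chalcone a native-type substrate of the isomerase, which sets C2 as S.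
3. Arylacetylene 10: 4-bromo-2-iodophenol is allylated at the iodine-bearing carbon with 6,7-epoxygeranyl bromide (E olefin bought in geranyl bromide). Hydride opens the epoxide to the tertiary alcohol, and Sonogashira coupling turns the bromide into the alkyne.
4. Ring order: rings A and B are bought as arenes. Ring C is the only ring made and is closed last, in the key step.

Key step: step 8

Assumption: chalcone isomerase (EC 5.5.1.6, for example the recombinant Medicago sativa enzyme) is taken as an available biocatalyst; the epoxide in 2 and 6 is carried racemic because its stereocentre is erased in step 4.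

**Route**

Step 1
Reactants: 1 geranyl bromide, (2E)-1-bromo-3,7-dimethylocta-2,6-diene
Product: 2 racemic 3-[(3E)-5-bromo-3-methylpent-3-en-1-yl]-2,2-dimethyloxirane (6,7-epoxygeranyl bromide)
Conditions: mCPBA (1.0 equiv), CH2Cl2, −15 → 0 °C; used crude
Reagents that add atoms: mCPBA, O=C(OO)c1cccc(Cl)c1
Why: Prilezhaev epoxidation, in which the electrophilic peracid takes the electron-rich 6,7-olefin because the 2,3-olefin is deactivated by the allylic C–Br bond; the epoxide is formed racemic, which is harmless because this stereocentre is erased in step 4.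

Step 2
Reactants: 3 4-bromo-2-iodophenol
Product: 4 (4-bromo-2-iodophenoxy)(tert-butyl)dimethylsilane
Conditions: TBSCl, imidazole, DMF, rt
Reagents that add atoms: TBSCl, CC(C)(C)[Si](C)(C)Cl
Why: Standard imidazole-promoted silyl ether formation, which masks the acidic phenol before the Grignard chemistry and leaves both carbon–halogen bonds untouched.

Step 3
Reactants: 4 (4-bromo-2-iodophenoxy)(tert-butyl)dimethylsilane; 2 6,7-epoxygeranyl bromide
Product: 6 racemic tert-butyl{4-bromo-2-[(2E)-5-(3,3-dimethyloxiran-2-yl)-3-methylpent-2-en-1-yl]phenoxy}dimethylsilane, via aryl Grignard reagent 5 (not isolated)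
Conditions: i-PrMgCl·LiCl, THF, −40 °C; then Li2CuCl4 (3 mol %), 2, −40 → 0 °C
Reagents that add atoms: none
Why: Halogen–magnesium exchange takes the C–I bond ortho to the silyloxy group and not the C–Br bond, and the copper-catalysed Grignard–allylic bromide cross-coupling then substitutes at the primary (alpha) carbon with retention of the E olefin, while the trisubstituted epoxide does not react below 0 °C.

Step 4
Reactants: 6 epoxide from step 3
Product: 7 (6E)-8-[5-bromo-2-(tert-butyldimethylsilyloxy)phenyl]-2,6-dimethyloct-6-en-2-ol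
Conditions: LiEt3BH, THF, 0 °C → rt; aq. NH4Cl
Reagents that add atoms: none
Why: SN2 hydride opening of the trisubstituted epoxide at its less substituted carbon gives the tertiary alcohol and removes the racemic stereocentre, with the aryl bromide, olefin and silyl ether inert.

Step 5
Reactants: 7 aryl bromide from step 4; 8 ethynyltrimethylsilane
Product: 9 (6E)-8-{2-(tert-butyldimethylsilyloxy)-5-[(trimethylsilyl)ethynyl]phenyl}-2,6-dimethyloct-6-en-2-ol
Conditions: PdCl2(PhCN)2 (3 mol %), P(t-Bu)3 (6 mol %), CuI (2 mol %), i-Pr2NH, 1,4-dioxane, rt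
Reagents that add atoms: none
Why: Sonogashira coupling, in which the electron-rich palladium/P(t-Bu)3 catalyst inserts into the electron-rich aryl bromide at room temperature and the free tertiary alcohol, olefin and silyl ether are tolerated.

Step 6
Reactants: 9 bis-silylated arylalkyne from step 5
Product: 10 4-ethynyl-2-[(2E)-7-hydroxy-3,7-dimethyloct-2-en-1-yl]phenol
Conditions: TBAF (2.2 equiv), THF, 0 °C; aq. NH4Cl; kept under argon and used promptly
Reagents that add atoms: none
Why: Fluoride-mediated desilylation cleaves the alkynyl C–Si and the aryl O–Si bond in one operation, driven by Si–F bond formation, and touches nothing else.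

Step 7
Reactants: 11 2,4,6-trihydroxybenzaldehyde
Product: 12 2,4-bis(tert-butyldimethylsilyloxy)-6-hydroxybenzaldehyde
Conditions: TBSCl (2.05 equiv), imidazole, CH2Cl2/DMF, 0 °C
Reagents that add atoms: TBSCl, CC(C)(C)[Si](C)(C)Cl
Why: Selective silylation, in which the 4-OH and one of the two equivalent ortho OH groups react while the last ortho OH is held back by its hydrogen bond to the formyl oxygen and stays free as the chelating group needed in step 8.

Step 8
Reactants: 10 4-ethynyl-2-[(2E)-7-hydroxy-3,7-dimethyloct-2-en-1-yl]phenol; 12 2,4-bis(tert-butyldimethylsilyloxy)-6-hydroxybenzaldehyde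
Product: 15 (2S)-5,7-dihydroxy-2-{4-hydroxy-3-[(2E)-7-hydroxy-3,7-dimethyloct-2-en-1-yl]phenyl}-2,3-dihydro-4H-chromen-4-one, via silylated chalcone 13 (not isolated), via free chalcone 14 (not isolated)
Conditions: [Rh(cod)Cl]2 (2.5 mol %), dppf (5 mol %), Na2CO3 (10 mol %), 1,4-dioxane, 80 °C, Ar; then Et3N·3HF, rt; then KH2PO4/K2HPO4 buffer pH 6.8 (10 % DMSO), chalcone isomerase (EC 5.5.1.6), 25 °C
Reagents that add atoms: none
Why: Proposed new method: the free ring A phenoxide of 12 binds monovalent rhodium next to the formyl group, C–H oxidative addition gives a chelated acyl rhodium hydride, syn hydrometalation of the terminal alkyne of 10 puts rhodium on the unsubstituted carbon and reductive elimination forms C3–C4 as the (E)-chalcone 13; Et3N·3HF then frees the two activated ring A phenols to give 14, which is stable at this mildly acidic stage, and the isomerase closes O1–C2 by conjugate addition of the 2'-oxyanion; the closest known reaction types are the rhodium-catalysed salicylaldehyde–alkyne hydroacylation/oxa-Michael relay to racemic chroman-4-ones and the chalcone isomerase cyclisation of 2',4',6'-trihydroxychalcones to (2S)-flavanones, and the new element is their telescoping on this substrate. Ring C closes in a 6-endo-trig oxa-Michael mode. The C2 stereocentre is set by the enzyme, which holds the enone so that the phenoxide adds to one face only and gives 2S under kinetic control. The step needs acyl delivery to the terminal alkyne carbon, which the unsubstituted terminus and the aryl group on the other carbon should secure, and it needs the non-enzymatic racemic closure to stay slow, which is secured by keeping the 4'- and 6'-oxygens silylated through the hot rhodium stage and by running the enzymatic stage near pH 6.8 at 25 °C. The free ring B phenol, the tertiary alcohol and the trisubstituted olefin are spectators in all three stages.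

**Compound list**

1 | geranyl bromide, (2E)-1-bromo-3,7-dimethylocta-2,6-diene | C/C(=C\CBr)CCC=C(C)C | starting material
2 | racemic 3-[(3E)-5-bromo-3-methylpent-3-en-1-yl]-2,2-dimethyloxirane | C/C(=C\CBr)CCC1OC1(C)C | intermediate
3 | 4-bromo-2-iodophenol | Oc1ccc(Br)cc1I | starting material
4 | (4-bromo-2-iodophenoxy)(tert-butyl)dimethylsilane | CC(C)(C)[Si](C)(C)Oc1ccc(Br)cc1I | intermediate
5 | [5-bromo-2-(tert-butyldimethylsilyloxy)phenyl]magnesium chloride (LiCl complex) | CC(C)(C)[Si](C)(C)Oc1ccc(Br)cc1[Mg]Cl | intermediate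
6 | racemic tert-butyl{4-bromo-2-[(2E)-5-(3,3-dimethyloxiran-2-yl)-3-methylpent-2-en-1-yl]phenoxy}dimethylsilane | C/C(=C\Cc1cc(Br)ccc1O[Si](C)(C)C(C)(C)C)CCC1OC1(C)C | intermediate
7 | (6E)-8-[5-bromo-2-(tert-butyldimethylsilyloxy)phenyl]-2,6-dimethyloct-6-en-2-ol | C/C(=C\Cc1cc(Br)ccc1O[Si](C)(C)C(C)(C)C)CCCC(C)(C)O | intermediate
8 | ethynyltrimethylsilane | C#C[Si](C)(C)C | starting material
9 | (6E)-8-{2-(tert-butyldimethylsilyloxy)-5-[(trimethylsilyl)ethynyl]phenyl}-2,6-dimethyloct-6-en-2-ol | C/C(=C\Cc1cc(C#C[Si](C)(C)C)ccc1O[Si](C)(C)C(C)(C)C)CCCC(C)(C)O | intermediate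
10 | 4-ethynyl-2-[(2E)-7-hydroxy-3,7-dimethyloct-2-en-1-yl]phenol | C/C(=C\Cc1cc(C#C)ccc1O)CCCC(C)(C)O | intermediate
11 | 2,4,6-trihydroxybenzaldehyde | O=Cc1c(O)cc(O)cc1O | starting material
12 | 2,4-bis(tert-butyldimethylsilyloxy)-6-hydroxybenzaldehyde | O=Cc1c(O)cc(O[Si](C)(C)C(C)(C)C)cc1O[Si](C)(C)C(C)(C)C | intermediate
13 | (2E)-1-[2,4-bis(tert-butyldimethylsilyloxy)-6-hydroxyphenyl]-3-{4-hydroxy-3-[(2E)-7-hydroxy-3,7-dimethyloct-2-en-1-yl]phenyl}prop-2-en-1-one | C/C(=C\Cc1cc(/C=C/C(=O)c2c(O)cc(O[Si](C)(C)C(C)(C)C)cc2O[Si](C)(C)C(C)(C)C)ccc1O)CCCC(C)(C)O | intermediate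
14 | (2E)-3-{4-hydroxy-3-[(2E)-7-hydroxy-3,7-dimethyloct-2-en-1-yl]phenyl}-1-(2,4,6-trihydroxyphenyl)prop-2-en-1-one | C/C(=C\Cc1cc(/C=C/C(=O)c2c(O)cc(O)cc2O)ccc1O)CCCC(C)(C)O | intermediate
15 | (2S)-5,7-dihydroxy-2-{4-hydroxy-3-[(2E)-7-hydroxy-3,7-dimethyloct-2-en-1-yl]phenyl}-2,3-dihydro-4H-chromen-4-one | C/C(=C\Cc1cc([C@@H]2CC(=O)c3c(O)cc(O)cc3O2)ccc1O)CCCC(C)(C)O | target

**Step count and risks**

Total step count: 8. Longest linear sequence: 6 (step 1 or 2, then steps 3, 4, 5, 6 and 8).

Steps most likely to fail:

1. Step 8 (Proposed new method). What may go wrong: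
   - hydrometalation in the opposite sense, giving the branched enone;
   - decarbonylation of the electron-rich acyl rhodium hydride;
   - silyl scrambling followed by racemic ring closure in the hot stage;
   - slow enzymatic turnover of a chalcone carrying a lipophilic ring B chain, so that background closure erodes the enantiomeric purity.

   Fallback with known chemistry, setting out from 7 and coming back at 15. Miyaura borylation of 7 (B2pin2, PdCl2(dppf), KOAc, dioxane, 80 °C) would give (6E)-8-[2-(tert-butyldimethylsilyloxy)-5-(4,4,5,5-tetramethyl-1,3,2-dioxaborolan-2-yl)phenyl]-2,6-dimethyloct-6-en-2-ol F1. Purchased 5,7-dihydroxy-4H-chromen-4-one F2 would be silylated (TBSOTf, 2,6-lutidine, CH2Cl2) to 5,7-bis(tert-butyldimethylsilyloxy)-4H-chromen-4-one F3. A rhodium-catalysed asymmetric 1,4-addition of F1 to F3 (Hayashi–Miyaura type; [Rh(C2H4)2Cl]2, an electron-poor chiral biaryl bisphosphine in the enantiomeric form that delivers 2S, catalytic K3PO4, toluene/H2O) would give the trisilylated (2S)-flavanone F4. Et3N·3HF in THF would then release 15 without base-induced racemisation.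

2. Step 3. What may go wrong: attack at the gamma carbon of the allylic bromide (branched isomer), rearrangement or opening of the epoxide by the Lewis-acidic magnesium salts, or partial loss of the E geometry.

   Fallback, setting out from 5 and coming back at 6. The Grignard reagent 5 would be quenched with Bu3SnCl to give tributyl[5-bromo-2-(tert-butyldimethylsilyloxy)phenyl]stannane F5. A Stille coupling of F5 with the allylic bromide 2 (Pd2(dba)3, tri(2-furyl)phosphine, THF, 50 °C) would form the same aryl–allyl bond under neutral conditions; zerovalent palladium inserts into the allylic C–Br bond well before the aryl C–Br bond, and the epoxide is not exposed to magnesium salts.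

3. Step 1. What may go wrong: competing epoxidation of the 2,3-olefin, or acid-promoted opening of the epoxide and loss of the allylic bromide during isolation.

   Fallback, setting out from 1 (with 5) and coming back at 7. Unmodified geranyl bromide 1 would be coupled with 5 under the step 3 conditions to give tert-butyl{4-bromo-2-[(2E)-3,7-dimethylocta-2,6-dien-1-yl]phenoxy}dimethylsilane F6. A Mukaiyama hydration (Co(acac)2, PhSiH3, O2, THF, rt) of the less hindered terminal olefin of F6 would give 7 directly, so that neither the epoxide nor the hydride step is needed.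

**Further compounds**

F1 | step 8 | (6E)-8-[2-(tert-butyldimethylsilyloxy)-5-(4,4,5,5-tetramethyl-1,3,2-dioxaborolan-2-yl)phenyl]-2,6-dimethyloct-6-en-2-ol | C/C(=C\Cc1cc(B2OC(C)(C)C(C)(C)O2)ccc1O[Si](C)(C)C(C)(C)C)CCCC(C)(C)O
F2 | step 8 | 5,7-dihydroxy-4H-chromen-4-one (purchased) | O=c1ccoc2cc(O)cc(O)c12
F3 | step 8 | 5,7-bis(tert-butyldimethylsilyloxy)-4H-chromen-4-one | O=c1ccoc2cc(O[Si](C)(C)C(C)(C)C)cc(O[Si](C)(C)C(C)(C)C)c12
F4 | step 8 | (2S)-5,7-bis(tert-butyldimethylsilyloxy)-2-{4-(tert-butyldimethylsilyloxy)-3-[(2E)-7-hydroxy-3,7-dimethyloct-2-en-1-yl]phenyl}-2,3-dihydro-4H-chromen-4-one | C/C(=C\Cc1cc([C@@H]2CC(=O)c3c(O[Si](C)(C)C(C)(C)C)cc(O[Si](C)(C)C(C)(C)C)cc3O2)ccc1O[Si](C)(C)C(C)(C)C)CCCC(C)(C)O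
F5 | step 3 | tributyl[5-bromo-2-(tert-butyldimethylsilyloxy)phenyl]stannane | CCCC[Sn](CCCC)(CCCC)c1cc(Br)ccc1O[Si](C)(C)C(C)(C)C
F6 | step 1 | tert-butyl{4-bromo-2-[(2E)-3,7-dimethylocta-2,6-dien-1-yl]phenoxy}dimethylsilane | C/C(=C\Cc1cc(Br)ccc1O[Si](C)(C)C(C)(C)C)CCC=C(C)C
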